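## Retrosynthetic overview

1. Target ⇐ double cross-metathesis (allyl → prenyl) of the diallyl congener 9; the acid-sensitive prenyl groups go on last.
2. 9 ⇐ Markovnikov hydration of the cyclohexene in spiro-hydrindene 7, delivered by the axial enol oxygen through a transient oxa-bridge (sets the C4 carbinol).
3. 7 ⇐ light-driven intramolecular Diels–Alder reaction of dienone 5, which is made in the same flask from diallyl trione 2 and (E)-8-oxolinalool 4 and rests in the dark as 2H-pyran 6; the cyclopentane, the cyclohexene and the spiro centre form together.
4. 2 ⇐ phlorisobutyrophenone 1; 4 ⇐ (R)-linalool 3 (the only source of chirality).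
5. Ring order: trione ring dearomatised (step 1) → temporary pyran, then five- and six-membered carbocycles together (step 3) → transient oxa-bridge (step 4).

Assumption: phlorisobutyrophenone and (R)-(−)-linalool are bought. The hydrindane atoms are labelled as in indane: C1 is the carbinol of the five-membered ring, C3a and C7a are the ring-fusion carbons, C4 is the second carbinol, C5 and C7 are CH2 groups and C6 is the spiro carbon. Linalool C3, C2, C1, C6, C7 and C8 become C1, C7a, C7, C3a, C4 and C5.

## Route

Step 1
Reactants: 1 phlorisobutyrophenone
Product: 2 diallyl trione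
Conditions: allyl bromide (2.2 equiv), NaOMe (2.5 equiv), MeOH, 0 °C to 20 °C
Reagents that add atoms: allyl bromide C=CCBr
Why: C-alkylation of the phloroglucinol phenoxide, in which the second allylation occurs at the already substituted ring carbon and dearomatises the ring (the known route to gem-dialkyl acylphloroglucinols; the 3,5-diallyl isomer is removed by chromatography), with no stereocentre formed.

Step 2
Reactants: 3 (R)-(−)-linalool
Product: 4 (E)-8-oxolinalool
Conditions: SeO2 (1.1 equiv), 1,4-dioxane, 80 °C
Reagents that add atoms: selenium dioxide O=[Se]=O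
Why: Riley allylic oxidation (ene reaction then [2,3]-shift) at the (E)-methyl group of the trisubstituted alkene, while the vinyl group has no allylic hydrogen and the C3 carbinol stereocentre is untouched.

Step 3
Reactants: 2 diallyl trione, 4 (E)-8-oxolinalool
Product: 7 spiro-hydrindene, via dienone 5 (not isolated), via 2H-pyran 6 (not isolated)
Conditions: ethylenediammonium diacetate (10 mol%), PhMe, 40 °C, dark; then degassed PhMe (to 0.01 M), hν (390 nm LED), 60 °C
Reagents that add atoms: none
Why: Proposed new method: Knoevenagel condensation at the only free ring CH gives dienone 5, which rests in the dark as 2H-pyran 6 (oxa-6π closure through the carbonyl next to the diallyl carbon, which keeps the chelated acyl-β-triketone intact, both pyran epimers being equivalent); light then drives the photochromic retro-oxa-6π opening back to s-cis 5 with that carbonyl held on the inside of the diene, and this electron-poor 1,1-diacyl diene is trapped by the tethered vinyl group in an intramolecular inverse-demand Diels–Alder reaction (closest known types: Knoevenagel/oxa-6π condensation, photoenolisation/Diels–Alder and thermal retro-6π/cycloaddition of 2H-pyrans); the trans-fused transition state with the C1 methyl anti to C7 sets C7a and C3a from the linalool carbinol, and the suprafacial addition places the inside carbonyl cis to H-3a, which fixes the spiro configuration.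

Step 4
Reactants: 7 spiro-hydrindene
Product: 9 diallyl congener of the target, via bridged enol ether 8 (not isolated)
Conditions: TsOH·H2O (20 mol%), CH2Cl2, 0 °C; then 1 M HCl, THF, 20 °C
Reagents that add atoms: water O
Why: Acid-catalysed Markovnikov hydroalkoxylation, in which protonation at C5 gives the tertiary C4 cation that can only be captured by the 1,3-diaxial enol oxygen of the axial acyl-side carbonyl (oxygen axial, cis to that carbonyl), followed by hydrolysis of the resulting vinylogous ester at its sp2 carbon, which frees the C4 alcohol with retention; the allyl groups would give only secondary cations and stay untouched.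

Step 5
Reactants: 9 diallyl congener of the target
Product: 10 target
Conditions: second-generation Grubbs catalyst (5 mol%), 2-methyl-2-butene (neat), 40 °C
Reagents that add atoms: 2-methyl-2-butene CC=C(C)C
Why: Olefin cross-metathesis of both terminal allyl groups to prenyl groups, where the trisubstituted products are inert once formed and the large excess of 2-methyl-2-butene favours cross-metathesis over ring closure of the gem-diallyl unit, and no stereocentre is touched.

## Compound list

1 | 2-methyl-1-(2,4,6-trihydroxyphenyl)propan-1-one (phlorisobutyrophenone) | CC(C)C(=O)c1c(O)cc(O)cc1O | starting material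
2 | 3,5-dihydroxy-4-(2-methylpropanoyl)-6,6-di(prop-2-en-1-yl)cyclohexa-2,4-dien-1-one (diallyl trione) | C=CCC1(CC=C)C(=O)C=C(O)C(C(=O)C(C)C)=C1O | intermediate
3 | (R)-(−)-linalool, (3R)-3,7-dimethylocta-1,6-dien-3-ol | CC(C)=CCC[C@@](C)(O)C=C | starting material
4 | (2E,6R)-6-hydroxy-2,6-dimethylocta-2,7-dienal ((E)-8-oxolinalool) | O=C/C(C)=C/CC[C@@](C)(O)C=C | intermediate
5 | dienone (not isolated): 5-hydroxy-2-[(2E,6R)-6-hydroxy-2,6-dimethylocta-2,7-dien-1-ylidene]-4-(2-methylpropanoyl)-6,6-di(prop-2-en-1-yl)cyclohex-4-ene-1,3-dione; at the exocyclic C=C the C1 carbonyl (next to the diallyl carbon) is cis to the C(Me)= carbon | C=CCC1(CC=C)C(=O)/C(=C\C(C)=C\CC[C@@](C)(O)C=C)C(=O)C(C(=O)C(C)C)=C1O | intermediate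
6 | 2H-pyran (not isolated, dark resting state of 5): 8,8-diallyl-7-hydroxy-2-[(3R)-3-hydroxy-3-methylpent-4-en-1-yl]-3-methyl-6-(2-methylpropanoyl)-2H-chromen-5(8H)-one, both C2 epimers; the pyran oxygen sits on the ring carbon next to the diallyl carbon | C=CCC1(CC=C)C2=C(C=C(C)C(CC[C@@](C)(O)C=C)O2)C(=O)C(C(=O)C(C)C)=C1O | intermediate
7 | spiro-hydrindene (Diels–Alder adduct): C6 of (1R,3aR,7aS)-1-hydroxy-1,4-dimethyl-2,3,3a,6,7,7a-hexahydro-1H-indene (C4=C5 double bond, trans ring fusion) is C2 of 6,6-diallyl-5-hydroxy-4-(2-methylpropanoyl)cyclohex-4-ene-1,3-dione; acyl-side carbonyl cis to H-7a, spiro carbon S as in the target | C=CCC1(CC=C)C(=O)[C@@]2(C[C@H]3[C@@H](CC[C@@]3(C)O)C(C)=C2)C(=O)C(C(=O)C(C)C)=C1O | intermediate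
8 | bridged enol ether (not isolated): 7 after addition of the axial acyl-side enol O–H across C4=C5; the axial O–C4 bond closes a 6-oxabicyclo[3.2.1]octane whose C7 is the alkoxy carbon of the vinylogous ester; all other centres unchanged | C=CCC1(CC=C)C(=O)[C@@]2(C[C@H]3[C@@H](CC[C@@]3(C)O)[C@]4(C)C2)C(O4)=C(C(=O)C(C)C)C1=O | intermediate
9 | diallyl congener of the target: (1R,3aR,4S,7aS)-1,4-dihydroxy-1,4-dimethyloctahydroindene spiro-fused at C6 (S) to C2 of 6,6-diallyl-5-hydroxy-4-(2-methylpropanoyl)cyclohex-4-ene-1,3-dione | C=CCC1(CC=C)C(=O)[C@@]2(C[C@H]3[C@@H](CC[C@@]3(C)O)[C@@](C)(O)C2)C(=O)C(C(=O)C(C)C)=C1O | intermediate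
10 | target: as 9 with two prenyl groups in place of the allyl groups; hydrindane (1R,3aR,4S,7aS), spiro carbon S, trans ring fusion, C4 hydroxyl cis to the acyl-side carbonyl | CC(C)=CCC1(CC=C(C)C)C(=O)[C@@]2(C[C@H]3[C@@H](CC[C@@]3(C)O)[C@@](C)(O)C2)C(=O)C(C(=O)C(C)C)=C1O | target

## Step count and risks

Total steps: 5. Longest linear sequence: 4 (steps 2, 3, 4, 5 from linalool, or 1, 3, 4, 5 from phlorisobutyrophenone).

Three steps most likely to fail:

Step 3 (the proposed new step). The photogenerated dienone may simply reclose, may undergo a [1,7]-hydrogen shift, or may lose its exocyclic geometry under light, which would give the spiro epimer. The fallback sets out from 2 (condensed with 4) and comes back at 7. The condensation is stopped before irradiation and 2H-pyran 6 is isolated by chromatography. The dienone in thermal equilibrium with it is then closed in the dark by the known rhodium-catalysed intramolecular diene–ene [4+2], which runs through a rhodacycle and not through a pericyclic transition state: RhCl(PPh3)3 (10 mol%), CF3CH2OH, 55 °C. The protic solvent keeps the acidic enol protonated and off the metal. This fallback makes no new compound (F0).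

Step 4. The Brønsted acid may ionise the tertiary C1 alcohol or trigger a hydride shift from C3a, which would scramble the ring fusion. The fallback sets out from 7 and comes back at 8. N-(phenylselanyl)phthalimide in CH2Cl2 at −78 °C forms a seleniranium ion on the more electron-rich ring alkene, which the axial enol oxygen opens at C4 to give the bridged selenide F1. Bu3SnH (in excess, to outrun radical cyclisation onto an allyl group) and AIBN in PhMe at 80 °C then remove the selenium to give 8, which is hydrolysed to 9 by the second stage of step 4.

Step 5. Ring-closing metathesis of the gem-diallyl unit to a spirocyclopentene may outrun cross-metathesis and not reverse. The fallback sets out from 9 and comes back at 10. OsO4 (catalytic) with NaIO4 in THF/H2O cleaves both allyl groups to the dialdehyde F2. Wittig olefination with excess Ph3P=CMe2 in THF (−78 °C to 0 °C) then installs both prenyl groups.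

Further compounds

F0 | step 3 | none | none
F1 | step 4 | bridged selenide: 8 carrying an axial phenylselanyl group on C5, trans to the bridging oxygen on C4 | C=CCC1(CC=C)C(=O)[C@@]2(C[C@H]3[C@@H](CC[C@@]3(C)O)[C@]4(C)[C@@H]2[Se]c5ccccc5)C(O4)=C(C(=O)C(C)C)C1=O
F2 | step 5 | dialdehyde: 9 with both allyl groups cut down to 2-oxoethyl groups | O=CCC1(CC=O)C(=O)[C@@]2(C[C@H]3[C@@H](CC[C@@]3(C)O)[C@@](C)(O)C2)C(=O)C(C(=O)C(C)C)=C1O
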